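The readings were generated by integration for substances that don't exist; the scatter is artificial.

3 questions stand on this flask: how it ends, how much Q has reacted, and how much D it holds.

| setting | beta | delta | epsilon | flask |
|---|---|---|---|---|
| Q | 0.010 M | 0.010 M | 0.020 M | 0.010 M |
| L | 7 equiv (fed, over 40 min) | 11 equiv (fed, over 40 min) | 5 equiv (fed, over 40 min) | 5.00 equiv (fed, over 40 min) |
| G | 0.60 equiv | 0.60 equiv | 0.60 equiv | 0.600 equiv |
| remark | run made earlier; the fed solution adds 0.10 times the starting volume | run made earlier; the fed solution adds 0.10 times the starting volume | run made earlier; the fed solution adds 0.10 times the starting volume | the fed solution adds 0.10 times the starting volume |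
| time |  |  |  | 25 h |

- beta (time / h: Q / %, D / %): 4.00: 72, 28; 10.0: 69, 29; 20.0: 73, 30; 30.0: 71, 28
- delta (time / h: Q / %, D / %): 4.00: 77, 26; 10.0: 75, 25; 20.0: 71, 29; 30.0: 74, 27
- epsilon (time / h: Q / %, D / %): 2.50: 87, 15; 6.00: 68, 33; 12.0: 63, 36; 30.0: 65, 34

(each reading ± 1.5 percentage points)

- every charge counts on the volume at the start, and the solution that is fed holds the whole dose
- solid, in amounts per volume of the solution: G
- at the start none of G is in solution
- the reaction counts as stopped when no species that holds the Q changes by six tenths of a point or more over the second half of the time

* the state of affairs at 25 h: stopped, and by what, or still going (for what has run out or reacted, a solid counts together with what of it has only dissolved) (forward and back rates have come level / it is still moving / all of Q has reacted / Z has run out first)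
* conversion of Q at 25 h
* amount of D at 25 h, in percent of the Q charged

I follow one unit of Q to its fork, into D or left as Q, and turn the settings in turn. Time comes first: beta reads D 28% at 4.00 h and 28% at 30.0 h, so within the scatter it has stopped moving, and I read a balance. For the other settings I form one number from the late readings of each run, at the volume after the feed:

quotient = D / (Q × reagent not in D)

beta: D 29.0%, quotient 145 M⁻¹

delta: D 27.0%, quotient 123 M⁻¹

This holding quotient, a conditional equilibrium constant, tells a unit's chance at the fork. More Q raises D by hand, through the higher concentration, and epsilon reads 35.0%. More L lowers the quotient, delta's reading being smaller than beta's, though 1.5 percentage points of scatter stands behind both. No run turned G.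

I draw the inverse quotient straight against L per litre through beta and delta. For the flask this gives 159 M⁻¹, and solving the balance gives D 30.1%.

The forecast says forward and back rates have come level, with conversion 29% and D 29%, since the flask “matches beta apart from having less L”. My figure differs from its D through the L line.

    Q + Z ⇌ D (K = 260 M⁻¹, k = 3.10 M⁻¹ min⁻¹)
    L + Z ⇌ E (K = 17.0 M⁻¹, k = 3.10 M⁻¹ min⁻¹)
    L ⇌ J (K = 0.270, k = 0.320 min⁻¹)
    G ⇌ Z, rate k4*(cs4 - [Z]) while solid is left; crystals form when [Z] > cs4 (solubility = 4.60 mM, k = 0.00870 min⁻¹)

The flask stops where forward and back rates have come level, with conversion 30.5% and D 30.5%, and its quotient is 163 M⁻¹, higher than beta's 145 M⁻¹. The step of Q and Z to D has done half its turnover by 1.77 h, far earlier than 25 h, and its backward turnover stands at 94% of the forward one. A run showing the forecast wrong has to shift D, and D has moved 5 points with G, moved alone, at 0.486 equiv or 0.724 equiv, or with Q, moved alone, at 0.00557 M or 0.0215 M. With Q at 0.025 M, the line gives quotient 117 M⁻¹ and D 37.4%; that flask holds 36.2%.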